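## The problem

The target is a biflavone ether. Unit 1 is genkwanin (5-hydroxy-7-methoxyflavone), and its ring B oxygen O4' is bonded to C8 of unit 2, an apigenin (5,7,4'-trihydroxyflavone). The molecule is achiral, so every difficulty is one of position. C8 of unit 2 lies between the C7 hydroxyl and the oxygen-bearing C8a on an electron-rich phloroglucinol-type ring. Closing the ether there by Ullmann coupling or aromatic substitution means attacking a doubly ortho-substituted carbon, and the isomeric C6 position must be excluded. 5,7-Dihydroxyflavones can also exchange 6- and 8-substituents by ring opening and reclosure (Wessely–Moser rearrangement) under harsh acid. Of five phenolic oxygens only O7 of unit 1 is methylated, so any protecting group has to leave by a method that spares an aryl methyl ether. Both γ-pyranone rings are vinylogous esters that open with hydroxide, and the free polyphenol is oxidised in base, so the late steps should be neutral or mildly acidic. The feature that allows a short route is ring A of unit 2: a resorcinol ring fused to the pyranone across C4a–C8a with oxygen on C5, C7 and C8. Carbons C5–C8 map onto a 1,3-dioxygenated butadiene with the aryloxy group on its terminal carbon, and C4a–C8a map onto the 5,6-double bond of a 2-arylpyran-4-one.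

## Retrosynthesis

**16 from 15.** The target 16 is traced back to its 4'''-O-benzyl ether 15 by cutting one O–CH2 bond. Benzyl is chosen because this oxygen has to pass through a lithium amide, strong acid, a peracid and heat, and because hydrogenolysis leaves the C7 methyl ether and the diaryl ether alone. A methyl group could not be told apart from the one that must stay. A silyl group would save this step but is less certain to survive the acid cyclisation that makes the pyranone. The forward step is a single neutral hydrogenolysis.

**15 from 11 and 7.** In 15 the bonds C8–C8a and C5–C4a of ring A of unit 2 are cut. This gives the 4-aryloxy-1-methoxy-1,3-bis(silyloxy)diene 11, which carries unit 1 complete, and the 5-sulfinyl-2-arylpyran-4-one 7. The neighbouring cut, the C8–O bond itself, would require a copper coupling at the crowded C8. Cutting the pyranone of unit 2 would only move the same ether problem to a phloroglucinol. The chosen cut removes one ring and two skeletal bonds and divides the molecule into two halves of similar size. The forward reaction must place the aryloxy carbon on C8a and the ketene acetal carbon on C4a. It must then shed the sulfur group (from adduct 12 to give 13) and the acetal methoxy group (to give arene 14) so that ring A aromatises. A sulfinyl group is preferred to a halogen on the pyranone because it activates the alkene more strongly and leaves thermally without base.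

**11 from 10, and 10 from 8 and 9.** Diene 11 is the silylated form of β-keto ester 10; three O–Si bonds are cut. Keto ester 10 is then cut at the O4'–CH2 bond into genkwanin 8 and methyl 4-chloro-3-oxobutanoate 9. The ether oxygen that is so hard to attach to C8 of an arene is thus attached to an sp3 carbon by SN2. The unhindered and more acidic 4'-hydroxyl of 8 reacts, and the chelated 5-hydroxyl stays out. The chelated 5-hydroxyl is silylated along with the keto ester, so it cannot protonate the ketene acetal. A route through an aryloxyacetic acid and two-carbon homologation would cost two more steps.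

**7 from 6, and 6 from 3 and 4.** Sulfoxide 7 comes from sulfide 6 by oxidation at sulfur. Pyranone 6 is cut at C2–C3 and O1–C6 into the enaminone 3 and 4-(benzyloxy)benzoyl chloride 4, by way of the open enaminodiketone 5. The alternative of acylating an aryl methyl ketone with a thioacetate and then formylating was set aside. In that 1,3-diketone the central methylene, not the sulfur-bearing one, is the more reactive site, so the formyl carbon could go to the wrong place. Sulfenylating a finished pyranone would raise a C3 versus C5 question. In 3 the sulfur is already on the right carbon.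

**3 from 1 and 2.** Enaminone 3 is cut at its C=C bond into 1-[(4-methylphenyl)sulfanyl]propan-2-one 1 and the formamide acetal 2. The methylene between sulfur and the ketone is the only strongly activated position of 1, so the one-carbon unit that becomes C8a of the target enters without ambiguity.

## Roads not taken

**Alternative 1: Danheiser benzannulation around the ether.** The cut is at C8a–C4a and C5–C6 of ring A of unit 2, with C8a–C8 opened and reclosed on the way.
- Forward step: the 4-aryloxy-3-silyloxycyclobutenone A2 is heated with the silyloxyacetylene A3. Electrocyclic opening to a vinylketene, (2+2) addition of the ynol ether, a second opening and a 6π closure give the phenol A1.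
- Merits: the substitution pattern follows from the pericyclic cascade. The aryloxy carbon ends next to a free phenol (the future ring oxygen) while the other two oxygens are silylated and so distinguished. The benzannulation type is well established, which the chosen key step is not.
- Weak points: A2 is a sensitive compound that needs several steps. A1 contains neither flavone heterocycle. Ring A must still be C-acylated at the position between the free hydroxyl and a silyloxy group without scrambling the silyl groups. The pyranone of unit 2 must then be closed, and the benzoate turned into the whole of unit 1 by a second flavone synthesis.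
- Comparison: this road is safer at its key step but well over twice as long. The chosen plan sets against it that both heterocycles, one of them bought as 8, are in place before ring A is made, and that ring A is the last ring formed.

**Alternative 2: Claisen folding of a cinnamoyl triketo ester.** The cut is at C4a–C5 of ring A of unit 1.
- Forward step: the triketo ester A5, under chelating magnesium alkoxide conditions, closes by attack of its C6 carbanion on the ester carbon to give the 2',4',6'-trihydroxychalcone A4. Oxidative cyclisation, selective 7-O-methylation and hydrogenolysis follow.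
- Merits: the cyclisation mode has precedent in polyketide-type models. The acylphloroglucinol pattern arises without a Friedel–Crafts step. The 7-hydroxyl can be methylated in the presence of the chelated 5-hydroxyl.
- Weak points: it builds the ring that is not the problem. A5 already contains the complete, tribenzylated unit 2 with its 8-aryloxy bond, so the crowded ether must first be made by a conventional arene coupling. The triketo ester can also close by aldol reaction to a resorcylate or by O-cyclisation to a pyranone, and its enone invites conjugate addition.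
- Comparison: in precedent for the ring closure this road is ahead. The chosen plan sets against it that it addresses the C8–O bond directly and takes unit 1, methyl ether included, from the natural product 8.

**Alternative 3: coumalate and ynol ether cycloaddition.** The cut is at C3'–C4' and C5'–C6' of ring B of unit 1.
- Forward step: methyl coumalate A7 and the aryl ethynyl ether A8 undergo an inverse-demand Diels–Alder reaction and decarboxylate to the 4-aryloxybenzoate A6.
- Merits: the ether oxygen is again attached away from a crowded arene carbon, this time by O-alkynylation of a phenol. The para relationship follows from the polarity of both partners. The reaction class is known and its only by-product is a gas, so at the key step this road is more secure than the chosen one.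
- Weak points: A8 requires a tetraoxygenated benzene with three different protecting groups. After the key step neither heterocycle exists. A6 needs site-selective acylation and pyranone closure for unit 2, and conversion of the ester into unit 1.
- Comparison: the chosen plan is much shorter and convergent. It pays for this with a key step that has no direct precedent.

Key step: step 6

Assumption: 1-[(4-methylphenyl)sulfanyl]propan-2-one, 4-(benzyloxy)benzoyl chloride, genkwanin and methyl 4-chloro-3-oxobutanoate are taken as catalogue compounds; the thio ketone is otherwise one S-alkylation away from 4-methylbenzenethiol and chloroacetone.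

## Route

Step 1
Reactants: 1 1-[(4-methylphenyl)sulfanyl]propan-2-one; 2 N,N-dimethylformamide dimethyl acetal
Product: 3 (3Z)-4-(dimethylamino)-3-[(4-methylphenyl)sulfanyl]but-3-en-2-one
Conditions: 2 (1.3 equiv), toluene, 90 °C, MeOH distilled off
Reagents that add atoms: none
Why: Aminomethylenation (enaminone formation) at the methylene flanked by sulfur and the ketone, which is far more acidic than the methyl group, the same site selectivity as with arylacetones; the push-pull alkene is configurationally labile and its geometry is of no consequence.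

Step 2
Reactants: 3 (3Z)-4-(dimethylamino)-3-[(4-methylphenyl)sulfanyl]but-3-en-2-one; 4 4-(benzyloxy)benzoyl chloride
Product: 6 2-[4-(benzyloxy)phenyl]-5-[(4-methylphenyl)sulfanyl]-4H-pyran-4-one, via enaminodiketone 5 (not isolated)
Conditions: LiN(SiMe3)2 (2.2 equiv), THF, −78 °C; 4, −78 → 0 °C; CF3CO2H, CH2Cl2, rt
Reagents that add atoms: none
Why: Claisen-type C-acylation of the kinetic lithium enolate of the methyl ketone (the second equivalent of base takes up the acidic diketone 5), then acid-promoted cyclisation in which the enol oxygen displaces dimethylamine by addition–elimination; this is the standard γ-pyranone synthesis from enaminones and acid chlorides.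

Step 3
Reactants: 6 2-[4-(benzyloxy)phenyl]-5-[(4-methylphenyl)sulfanyl]-4H-pyran-4-one
Product: 7 2-[4-(benzyloxy)phenyl]-5-[(4-methylphenyl)sulfinyl]-4H-pyran-4-one (racemic at sulfur)
Conditions: mCPBA (1.0 equiv), CH2Cl2, −40 → 0 °C
Reagents that add atoms: 3-chloroperoxybenzoic acid (mCPBA), O=C(OO)c1cccc(Cl)c1
Why: Electrophilic oxidation of the sulfide with one equivalent of peracid at low temperature stops at the sulfoxide; the pyranone double bonds are electron-poor vinylogous-ester alkenes and the benzyl ether is inert; the new sulfur stereocentre forms racemic and is lost in step 6.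

Step 4
Reactants: 8 genkwanin (5-hydroxy-2-(4-hydroxyphenyl)-7-methoxy-4H-chromen-4-one); 9 methyl 4-chloro-3-oxobutanoate
Product: 10 methyl 4-[4-(5-hydroxy-7-methoxy-4-oxo-4H-chromen-2-yl)phenoxy]-3-oxobutanoate
Conditions: NaH (3.2 equiv), DMF, 0 °C; 9 (1.3 equiv), 0 °C → rt; aq. NH4Cl
Reagents that add atoms: none
Why: Williamson ether synthesis (SN2) by the 4'-phenoxide, the more acidic and unhindered hydroxyl, on the primary chloride of 9 held as its sodium enolate, following the excess-base protocol used for 4-alkoxy- and 4-aryloxyacetoacetates; the 5-oxide is chelated to the carbonyl and is a poor nucleophile.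

Step 5
Reactants: 10 methyl 4-[4-(5-hydroxy-7-methoxy-4-oxo-4H-chromen-2-yl)phenoxy]-3-oxobutanoate
Product: 11 7-methoxy-2-[4-({(1Z,3Z)-4-methoxy-2,4-bis[(trimethylsilyl)oxy]buta-1,3-dien-1-yl}oxy)phenyl]-5-[(trimethylsilyl)oxy]-4H-chromen-4-one
Conditions: Me3SiOTf (3.6 equiv), Et3N (4.5 equiv), Et2O–toluene, 0 °C → rt; salt layer removed, evaporated, used crude
Reagents that add atoms: trimethylsilyl trifluoromethanesulfonate, C[Si](C)(C)OS(=O)(=O)C(F)(F)F
Why: Soft enolisation with silyl triflate and triethylamine converts β-keto esters in one operation into 1-alkoxy-1,3-bis(silyloxy)buta-1,3-dienes (O-silylation of the enol, then of the ester carbonyl with loss of the γ-proton next to the aryloxy group) and silylates the chelated 5-hydroxyl; no lithium amide is used that could metalate C3 of the flavone, and the aryloxy group is expected trans to the diene backbone as drawn.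

Step 6
Reactants: 11 7-methoxy-2-[4-({(1Z,3Z)-4-methoxy-2,4-bis[(trimethylsilyl)oxy]buta-1,3-dien-1-yl}oxy)phenyl]-5-[(trimethylsilyl)oxy]-4H-chromen-4-one; 7 2-[4-(benzyloxy)phenyl]-5-[(4-methylphenyl)sulfinyl]-4H-pyran-4-one
Product: 15 2-[4-(benzyloxy)phenyl]-5,7-dihydroxy-8-[4-(5-hydroxy-7-methoxy-4-oxo-4H-chromen-2-yl)phenoxy]-4H-chromen-4-one, via sulfinyl cycloadduct 12 (not isolated), via dihydrochromenone silyl ketal 13 (not isolated), via tris(trimethylsilyl) ether 14 (not isolated)
Conditions: 11 (1.5 equiv), toluene, powdered 4 Å sieves, rt → 85 °C; then 1 M HCl, THF–MeOH, rt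
Reagents that add atoms: none
Why: Proposed new method: the electron-rich diene 11 should add across the C5=C6 bond of 7, the only pyranone double bond activated by both the ring ketone and the sulfinyl group, with its aryloxy-bearing terminus (the most nucleophilic carbon of a 1-alkoxy-1,3-bis(silyloxy)diene) bonding to the β-carbon C6 and its ketene acetal carbon to the sulfinyl-bearing C5, either as a concerted (4+2) cycloaddition or as a Mukaiyama–Michael addition followed by 6-exo-trig attack of the α-sulfinyl enolate on the O-silyl oxocarbenium carbon, both giving 12. The closest known chemistry is the regiocontrolled annulation of 1,3-dioxygenated silyloxydienes onto halo- and sulfinylquinones and the Diels–Alder and sulfoxide-elimination sequence of 3-sulfinylchromones; a monocyclic 5-sulfinylpyran-4-one has not been used in this way. In 12 the sulfoxide sits on a quaternary carbon next to the ketone with a single β-hydrogen at C8a, so thermal syn elimination of the sulfenic acid restores the pyranone double bond in 13. 1,4-Loss of methanol from the mixed silyl ketal at C5 and the doubly allylic C8–H then gives arene 14, and dilute acid removes the three silyl groups to give 15. Ring A is therefore closed by the new C8–C8a and C5–C4a bonds and aromatised by two eliminations; the sp3 centres of 12 and 13 are transient, no stereocentre remains, and racemic 7 is sufficient. The selectivity needed is regiochemical (aryloxy at C8 beside the ring oxygen, chelated hydroxyl at C5) and is secured by polarity matching, since C6 is the acceptor carbon of the sulfinyl enone while C2 is blocked and deactivated by the 4-benzyloxyphenyl group. The sieves and the excess of 11 take up the water formed when the sulfenic acid self-condenses, which would otherwise hydrolyse the ketene acetal.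

Step 7
Reactants: 15 2-[4-(benzyloxy)phenyl]-5,7-dihydroxy-8-[4-(5-hydroxy-7-methoxy-4-oxo-4H-chromen-2-yl)phenoxy]-4H-chromen-4-one
Product: 16 5,7-dihydroxy-8-[4-(5-hydroxy-7-methoxy-4-oxo-4H-chromen-2-yl)phenoxy]-2-(4-hydroxyphenyl)-4H-chromen-4-one (CNP0424791.0)
Conditions: H2 (1 atm), Pd/C (10 wt %), THF–MeOH, rt
Reagents that add atoms: none
Why: Heterogeneous hydrogenolysis of the single benzyl aryl ether; the diaryl ether, the methyl ether and the flavone C2=C3 bonds are not reduced at atmospheric pressure and room temperature.

## Compound list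

1 | 1-[(4-methylphenyl)sulfanyl]propan-2-one | CC(=O)CSc1ccc(C)cc1 | starting material
2 | N,N-dimethylformamide dimethyl acetal | COC(OC)N(C)C | starting material
3 | (3Z)-4-(dimethylamino)-3-[(4-methylphenyl)sulfanyl]but-3-en-2-one (labile push-pull alkene) | CC(=O)/C(Sc1ccc(C)cc1)=C/N(C)C | intermediate
4 | 4-(benzyloxy)benzoyl chloride | O=C(Cl)c1ccc(OCc2ccccc2)cc1 | starting material
5 | (4Z)-1-[4-(benzyloxy)phenyl]-5-(dimethylamino)-4-[(4-methylphenyl)sulfanyl]pent-4-ene-1,3-dione (not isolated) | O=C(CC(=O)/C(Sc1ccc(C)cc1)=C/N(C)C)c1ccc(OCc2ccccc2)cc1 | intermediate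
6 | 2-[4-(benzyloxy)phenyl]-5-[(4-methylphenyl)sulfanyl]-4H-pyran-4-one | O=c1cc(-c2ccc(OCc3ccccc3)cc2)occ1Sc1ccc(C)cc1 | intermediate
7 | 2-[4-(benzyloxy)phenyl]-5-[(4-methylphenyl)sulfinyl]-4H-pyran-4-one, racemic at sulfur | O=c1cc(-c2ccc(OCc3ccccc3)cc2)occ1S(=O)c1ccc(C)cc1 | intermediate
8 | genkwanin, 5-hydroxy-2-(4-hydroxyphenyl)-7-methoxy-4H-chromen-4-one | COc1cc(O)c2c(=O)cc(-c3ccc(O)cc3)oc2c1 | starting material
9 | methyl 4-chloro-3-oxobutanoate | COC(=O)CC(=O)CCl | starting material
10 | methyl 4-[4-(5-hydroxy-7-methoxy-4-oxo-4H-chromen-2-yl)phenoxy]-3-oxobutanoate | COC(=O)CC(=O)COc1ccc(-c2cc(=O)c3c(O)cc(OC)cc3o2)cc1 | intermediate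
11 | 7-methoxy-2-[4-({(1Z,3Z)-4-methoxy-2,4-bis[(trimethylsilyl)oxy]buta-1,3-dien-1-yl}oxy)phenyl]-5-[(trimethylsilyl)oxy]-4H-chromen-4-one | CO/C(O[Si](C)(C)C)=C/C(O[Si](C)(C)C)=C/Oc1ccc(-c2cc(=O)c3c(O[Si](C)(C)C)cc(OC)cc3o2)cc1 | intermediate
12 | 2-[4-(benzyloxy)phenyl]-5-methoxy-8-{4-[7-methoxy-4-oxo-5-(trimethylsilyloxy)-4H-chromen-2-yl]phenoxy}-4a-[(4-methylphenyl)sulfinyl]-5,7-bis(trimethylsilyloxy)-4a,5,8,8a-tetrahydro-4H-chromen-4-one; racemic mixture of diastereomers, no configuration carried forward (not isolated) | COC1(O[Si](C)(C)C)C=C(O[Si](C)(C)C)C(Oc3ccc(-c4cc(=O)c5c(O[Si](C)(C)C)cc(OC)cc5o4)cc3)C2OC(-c3ccc(OCc4ccccc4)cc3)=CC(=O)C12S(=O)c1ccc(C)cc1 | intermediate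
13 | 2-[4-(benzyloxy)phenyl]-5-methoxy-8-{4-[7-methoxy-4-oxo-5-(trimethylsilyloxy)-4H-chromen-2-yl]phenoxy}-5,7-bis(trimethylsilyloxy)-5,8-dihydro-4H-chromen-4-one; racemic mixture of diastereomers (not isolated) | COC1(O[Si](C)(C)C)C=C(O[Si](C)(C)C)C(Oc3ccc(-c4cc(=O)c5c(O[Si](C)(C)C)cc(OC)cc5o4)cc3)C2=C1C(=O)C=C(-c1ccc(OCc3ccccc3)cc1)O2 | intermediate
14 | 2-[4-(benzyloxy)phenyl]-8-{4-[7-methoxy-4-oxo-5-(trimethylsilyloxy)-4H-chromen-2-yl]phenoxy}-5,7-bis(trimethylsilyloxy)-4H-chromen-4-one (not isolated) | COc1cc(O[Si](C)(C)C)c2c(=O)cc(-c3ccc(Oc4c(O[Si](C)(C)C)cc(O[Si](C)(C)C)c5c(=O)cc(-c6ccc(OCc7ccccc7)cc6)oc45)cc3)oc2c1 | intermediate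
15 | 2-[4-(benzyloxy)phenyl]-5,7-dihydroxy-8-[4-(5-hydroxy-7-methoxy-4-oxo-4H-chromen-2-yl)phenoxy]-4H-chromen-4-one | COc1cc(O)c2c(=O)cc(-c3ccc(Oc4c(O)cc(O)c5c(=O)cc(-c6ccc(OCc7ccccc7)cc6)oc45)cc3)oc2c1 | intermediate
16 | 5,7-dihydroxy-8-[4-(5-hydroxy-7-methoxy-4-oxo-4H-chromen-2-yl)phenoxy]-2-(4-hydroxyphenyl)-4H-chromen-4-one (CNP0424791.0, achiral) | COc1cc(O)c2c(=O)cc(-c3ccc(Oc4c(O)cc(O)c5c(=O)cc(-c6ccc(O)cc6)oc45)cc3)oc2c1 | target

## Step count and risks

Total step count: 7. Longest linear sequence: 5 steps (steps 1, 2, 3, 6, 7 from compound 1); the diene branch is 4 steps (steps 4, 5, 6, 7 from compound 8).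

**Step 6 (key step, proposed new method).** Three things may go wrong. Conjugate addition at C6 may be followed by opening of the pyranone ring (retro-oxa-Michael) in place of ring closure, so that the benzene ring is assembled from the wrong atoms. The pyranone may be too weak an acceptor, so that the diene is consumed by desilylation before it adds. Released sulfenic acid may protonate the ketene acetal.

The fallback uses known chemistry and makes the ether at the arene. It sets out from 8 and returns at 16. Apigenin F1 is perbenzylated (BnBr, K2CO3, DMF, 80 °C) to 5,7-bis(benzyloxy)-2-[4-(benzyloxy)phenyl]-4H-chromen-4-one F2. This is iodinated at C8, the usual site for 5,7-dialkoxyflavones (N-iodosuccinimide, CF3CO2H, CH2Cl2), to the 8-iodide F3. Ullmann ether synthesis of F3 with the 4'-hydroxyl of 8 (CuI, N,N-dimethylglycine, Cs2CO3, dioxane, 100 °C) gives the tribenzyl ether F4. Hydrogenolysis (H2, Pd/C) gives 16. This coupling is at the crowded carbon the main route avoids, so it is expected to be slow, but the reaction type is established.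

**Step 5.** The second silylation may stop short or occur at carbon C2. The silyl triflate may activate the flavone carbonyl towards attack by the newly formed diene. The product may hydrolyse on handling.

The fallback replaces soft enolisation by the two-stage amide-base protocol. It sets out from 10 and returns at 11. Me3SiCl and Et3N in toluene give the silyl enol ether methyl (2Z)-4-{4-[7-methoxy-4-oxo-5-(trimethylsilyloxy)-4H-chromen-2-yl]phenoxy}-3-(trimethylsilyloxy)but-2-enoate F5. Deprotonation of F5 at the aryloxy-bearing carbon with LiN(iPr)2 in THF at −78 °C and a Me3SiCl quench give 11.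

**Step 4.** Enolisation of the chloro keto ester may slow the displacement enough for self-condensation of 9 to take over. Some alkylation at O5 or at the acidic carbon of the product may also occur.

The fallback uses a masked, non-enolisable electrophile. It sets out from 8 and returns at 10. Alkylation of 8 with methyl (2E)-4-chloro-3-methoxybut-2-enoate F6 (K2CO3, DMF, 50 °C) gives the enol ether methyl (2E)-4-[4-(5-hydroxy-7-methoxy-4-oxo-4H-chromen-2-yl)phenoxy]-3-methoxybut-2-enoate F7. Hydrolysis of the enol ether of F7 (1 M HCl, THF, rt) gives 10.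

**Step 2.** O-acylation or double acylation of the enolate by the acid chloride may compete with the wanted C-acylation.

The fallback builds the diketone by aldol addition and oxidation. It sets out from 3 and returns at 5, and so at 6. The lithium enolate of 3 (LiN(SiMe3)2, THF, −78 °C) adds to 4-(benzyloxy)benzaldehyde F8 to give the racemic aldol (4Z)-1-[4-(benzyloxy)phenyl]-5-(dimethylamino)-1-hydroxy-4-[(4-methylphenyl)sulfanyl]pent-4-en-3-one F9. Dess–Martin periodinane oxidises F9 to 5, and CF3CO2H closes 5 to 6 as in the main route.

## Further compounds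

F1 | step 6 | apigenin, 5,7-dihydroxy-2-(4-hydroxyphenyl)-4H-chromen-4-one (purchased) | O=c1cc(-c2ccc(O)cc2)oc2cc(O)cc(O)c12
F2 | step 6 | 5,7-bis(benzyloxy)-2-[4-(benzyloxy)phenyl]-4H-chromen-4-one | O=c1cc(-c2ccc(OCc3ccccc3)cc2)oc2cc(OCc3ccccc3)cc(OCc3ccccc3)c12
F3 | step 6 | 5,7-bis(benzyloxy)-2-[4-(benzyloxy)phenyl]-8-iodo-4H-chromen-4-one | O=c1cc(-c2ccc(OCc3ccccc3)cc2)oc2c(I)c(OCc3ccccc3)cc(OCc3ccccc3)c12
F4 | step 6 | 5,7-bis(benzyloxy)-2-[4-(benzyloxy)phenyl]-8-[4-(5-hydroxy-7-methoxy-4-oxo-4H-chromen-2-yl)phenoxy]-4H-chromen-4-one | COc1cc(O)c2c(=O)cc(-c3ccc(Oc4c(OCc5ccccc5)cc(OCc5ccccc5)c5c(=O)cc(-c6ccc(OCc7ccccc7)cc6)oc45)cc3)oc2c1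
F5 | step 5 | methyl (2Z)-4-{4-[7-methoxy-4-oxo-5-(trimethylsilyloxy)-4H-chromen-2-yl]phenoxy}-3-(trimethylsilyloxy)but-2-enoate | COC(=O)/C=C(\O[Si](C)(C)C)COc1ccc(-c2cc(=O)c3c(O[Si](C)(C)C)cc(OC)cc3o2)cc1
F6 | step 4 | methyl (2E)-4-chloro-3-methoxybut-2-enoate (purchased) | COC(=O)/C=C(/OC)CCl
F7 | step 4 | methyl (2E)-4-[4-(5-hydroxy-7-methoxy-4-oxo-4H-chromen-2-yl)phenoxy]-3-methoxybut-2-enoate | COC(=O)/C=C(/OC)COc1ccc(-c2cc(=O)c3c(O)cc(OC)cc3o2)cc1
F8 | step 2 | 4-(benzyloxy)benzaldehyde (purchased) | O=Cc1ccc(OCc2ccccc2)cc1
F9 | step 2 | (4Z)-1-[4-(benzyloxy)phenyl]-5-(dimethylamino)-1-hydroxy-4-[(4-methylphenyl)sulfanyl]pent-4-en-3-one, racemic | OC(CC(=O)/C(Sc1ccc(C)cc1)=C/N(C)C)c1ccc(OCc2ccccc2)cc1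
A1 | alternative 1 | methyl 4-[2-hydroxy-4,6-bis(triisopropylsilyloxy)phenoxy]benzoate | COC(=O)c1ccc(Oc2c(O)cc(O[Si](C(C)C)(C(C)C)C(C)C)cc2O[Si](C(C)C)(C(C)C)C(C)C)cc1
A2 | alternative 1 | methyl 4-({2-oxo-4-[(triisopropylsilyl)oxy]cyclobut-3-en-1-yl}oxy)benzoate, racemic | COC(=O)c1ccc(OC2C(=O)C=C2O[Si](C(C)C)(C(C)C)C(C)C)cc1
A3 | alternative 1 | (ethynyloxy)triisopropylsilane | C#CO[Si](C(C)C)(C(C)C)C(C)C
A4 | alternative 2 | (2E)-3-[4-({5,7-bis(benzyloxy)-2-[4-(benzyloxy)phenyl]-4-oxo-4H-chromen-8-yl}oxy)phenyl]-1-(2,4,6-trihydroxyphenyl)prop-2-en-1-one | O=C(/C=C/c1ccc(Oc2c(OCc3ccccc3)cc(OCc3ccccc3)c3c(=O)cc(-c4ccc(OCc5ccccc5)cc4)oc23)cc1)c1c(O)cc(O)cc1O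
A5 | alternative 2 | methyl (8E)-9-[4-({5,7-bis(benzyloxy)-2-[4-(benzyloxy)phenyl]-4-oxo-4H-chromen-8-yl}oxy)phenyl]-3,5,7-trioxonon-8-enoate | COC(=O)CC(=O)CC(=O)CC(=O)/C=C/c1ccc(Oc2c(OCc3ccccc3)cc(OCc3ccccc3)c3c(=O)cc(-c4ccc(OCc5ccccc5)cc4)oc23)cc1
A6 | alternative 3 | methyl 4-[2,4-bis(benzyloxy)-6-(methoxymethoxy)phenoxy]benzoate | COC(=O)c1ccc(Oc2c(OCOC)cc(OCc3ccccc3)cc2OCc2ccccc2)cc1
A7 | alternative 3 | methyl coumalate, methyl 2-oxo-2H-pyran-5-carboxylate | COC(=O)C1=COC(=O)C=C1
A8 | alternative 3 | 1,5-bis(benzyloxy)-2-(ethynyloxy)-3-(methoxymethoxy)benzene | C#COc1c(OCOC)cc(OCc2ccccc2)cc1OCc1ccccc1
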